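## Plan

1. Numbering: the ring atoms run from C1 (carries the exocyclic CH2) through C2 and C3 to C14 (free carbinol). C18 is the acetoxymethyl carbon on C11.
2. Enabling feature: in the only ring, the 14-membered carbocycle, C2–C1(=CH2) is an allyl unit substituted only at its central carbon, so its two CH2 ends are interchangeable. The adjacent C3 is allylic to the E C4=C5 alkene and can carry a removable PhSO2 group, so the ring is cut at C2–C3.
3. The open chain is cut again at C11–C12 (sp2–sp3 cross-coupling) and at C8–C9 (allylboration). This gives C3–C8 with the isopropenyl group (geranyl bromide), C9–C11 with C18 (but-2-yne-1,4-diol), and C12–C14/C1/C2 (aldehyde plus acrylate).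
4. Forward order: C8–C9, then C11–C12, then ring closure at C2–C3, then loss of the sulfone, TES-to-acetate exchange at C9 and C18, and release of the C14 hydroxyl.
5. Stereochemistry: C14 (R) comes from an amine-catalysed asymmetric Morita–Baylis–Hillman reaction. C8 (R) and C9 (S) come from one allylboration, anti from the E boronate through a chair and absolute sense from a chiral phosphoric acid. C4=C5 (E) is carried over from geranyl, and C10=C11 comes from trans-hydroalumination/iodination followed by a stereoretentive coupling.

Key step: step 18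

Assumption: (R)-TRIP is taken to direct the allyl group to the Re face of the iodo enal, as it does with simple allyl and crotyl pinacolboronates; if the sense were reversed, the (S)-acid would be used.

## Route

Step 1
Reactants: 1 geranyl bromide
Product: 2 geranyl phenyl sulfone
Conditions: PhSO2Na, DMF, rt
Reagents that add atoms: sodium benzenesulfinate, [Na+].[O-]S(=O)c1ccccc1
Why: SN2 S-alkylation of the sulfinate by the primary allylic bromide should install the C3 sulfone without touching the E alkene that becomes C4=C5.

Step 2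
Reactants: 2 geranyl phenyl sulfone
Product: 3 (2E,6E)-2,6-dimethyl-8-(phenylsulfonyl)octa-2,6-dien-1-ol
Conditions: SeO2 (cat.), t-BuOOH, CH2Cl2, 0 °C to rt
Reagents that add atoms: tert-butyl hydroperoxide, CC(C)(C)OO (oxygen atom, passed on through SeO2, O=[Se]=O)
Why: Catalytic SeO2 allylic oxidation (ene reaction then [2,3]-shift) should pick the electron-richer alkene remote from the sulfone and oxidise its E methyl group, which fixes the E geometry later translated into the anti C8/C9 relationship.

Step 3
Reactants: 3 (2E,6E)-2,6-dimethyl-8-(phenylsulfonyl)octa-2,6-dien-1-ol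
Product: 4 [(2E,6E)-8-bromo-3,7-dimethylocta-2,6-dien-1-yl]sulfonylbenzene
Conditions: PBr3, THF, 0 °C
Reagents that add atoms: phosphorus tribromide, BrP(Br)Br
Why: Bromination of a primary allylic alcohol through its phosphite ester is an SN2 process that should proceed at low temperature without allylic shift or loss of geometry.

Step 4
Reactants: 4 [(2E,6E)-8-bromo-3,7-dimethylocta-2,6-dien-1-yl]sulfonylbenzene
Product: 5 pinacol [(2E,6E)-2,6-dimethyl-8-(phenylsulfonyl)octa-2,6-dien-1-yl]boronate
Conditions: B2pin2, Pd2(dba)3 (cat.), THF, 60 °C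
Reagents that add atoms: bis(pinacolato)diboron, CC1(C)OB(OC1(C)C)B1OC(C)(C)C(C)(C)O1
Why: Palladium-catalysed borylation of an allylic halide should give the linear primary allylboronate with retained alkene geometry, because the phosphine-free catalyst ionises the bromide far faster than the allylic sulfone.

Step 5
Reactants: 6 but-2-yne-1,4-diol
Product: 7 4-(triethylsilyloxy)but-2-yn-1-ol
Conditions: TESCl, imidazole, 6 in excess, DMF, 0 °C
Reagents that add atoms: chlorotriethylsilane, CC[Si](Cl)(CC)CC
Why: Statistical monosilylation of a cheap symmetrical diol used in excess should favour the mono ether, whose oxygen becomes the C18 oxygen.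

Step 6
Reactants: 7 4-(triethylsilyloxy)but-2-yn-1-ol
Product: 9 (2Z)-3-iodo-4-(triethylsilyloxy)but-2-en-1-ol, via cyclic sodium alkenylalanate 8 (not isolated)
Conditions: NaAlH2(OCH2CH2OMe)2, THF, 0 °C to rt; then I2, −78 to 0 °C
Reagents that add atoms: iodine, II
Why: Hydroxyl-directed trans-hydroalumination of the propargylic alcohol places aluminium on the distal alkyne carbon (C11) inside a five-membered alkoxyalanate, and iododealumination with retention should give the Z iodide in which the iodine, later C12, is cis to C9.

Step 7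
Reactants: 9 (2Z)-3-iodo-4-(triethylsilyloxy)but-2-en-1-ol
Product: 10 (2Z)-3-iodo-4-(triethylsilyloxy)but-2-enal
Conditions: MnO2, CH2Cl2, rt
Reagents that add atoms: none
Why: Neutral heterogeneous MnO2 oxidation is selective for allylic alcohols and should spare the TES ether and the Z geometry, provided the enal is used at once.

Step 8
Reactants: 5 pinacol [(2E,6E)-2,6-dimethyl-8-(phenylsulfonyl)octa-2,6-dien-1-yl]boronate; 10 (2Z)-3-iodo-4-(triethylsilyloxy)but-2-enal
Product: 12 (2Z,4R,5R,8E)-2-iodo-8-methyl-10-(phenylsulfonyl)-5-(prop-1-en-2-yl)-1-(triethylsilyloxy)deca-2,8-dien-4-ol, via O-pinacolboryl ether 11 (not isolated)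
Conditions: (R)-TRIP [(R)-3,3'-bis(2,4,6-triisopropylphenyl)-1,1'-binaphthyl-2,2'-diyl hydrogen phosphate, 10 mol%], 4 Å MS, toluene, −30 °C; aqueous work-up
Reagents that add atoms: none
Why: In this chiral-phosphoric-acid-catalysed allylboration the closed Zimmerman–Traxler chair turns the E geometry of 5 into the anti C8/C9 relationship and creates the isopropenyl group by allyl transposition, while the acid bound to a boronate oxygen should expose the Re face of 10 and so set C8 (R) and C9 as in the target (C9 reads R here only because iodine raises the rank of C10).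

Step 9
Reactants: 12 the homoallylic alcohol of step 8
Product: 13 C9 triethylsilyl ether of 12
Conditions: TESOTf, 2,6-lutidine, CH2Cl2, −78 to 0 °C
Reagents that add atoms: triethylsilyl triflate, CC[Si](CC)(CC)OS(=O)(=O)C(F)(F)F
Why: Silylation with a silyl triflate and a hindered base is the standard way to cap a crowded secondary allylic alcohol, and it gives an ether that no palladium step can ionise.

Step 10
Reactants: 14 3-(tert-butyldimethylsilyloxy)propanal; 15 1,1,1,3,3,3-hexafluoropropan-2-yl acrylate
Product: 16 1,1,1,3,3,3-hexafluoropropan-2-yl (3R)-5-(tert-butyldimethylsilyloxy)-3-hydroxy-2-methylidenepentanoate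
Conditions: β-isocupreidine (10 mol%), DMF, −55 °C
Reagents that add atoms: none
Why: In this asymmetric Morita–Baylis–Hillman reaction the quinuclidine nitrogen adds to the activated acrylate and the phenolic OH of the catalyst organises the aldol and elimination steps, so the (R)-adduct should be released, which sets C14 and assembles C12–C14, C1, C2 and the exocyclic CH2.

Step 11
Reactants: 16 the hexafluoroisopropyl ester of step 10
Product: 17 methyl (3R)-5-(tert-butyldimethylsilyloxy)-3-hydroxy-2-methylidenepentanoate
Conditions: MeOH, Et3N, rt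
Reagents that add atoms: methanol, CO
Why: Amine-promoted transesterification of the activated fluoroalkyl ester should give the robust methyl ester, which then masks the C2 oxygen function until step 16.

Step 12
Reactants: 17 the methyl ester of step 11
Product: 18 methyl (3R)-3,5-bis(tert-butyldimethylsilyloxy)-2-methylidenepentanoate
Conditions: TBSOTf, 2,6-lutidine, CH2Cl2, 0 °C
Reagents that add atoms: tert-butyldimethylsilyl triflate, CC(C)(C)[Si](C)(C)OS(=O)(=O)C(F)(F)F
Why: Standard triflate silylation protects the C14 hydroxyl with the group that must outlast both TES ethers.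

Step 13
Reactants: 18 the bis-TBS ether of step 12
Product: 19 methyl (3R)-3-(tert-butyldimethylsilyloxy)-5-hydroxy-2-methylidenepentanoate
Conditions: HF·pyridine, pyridine, THF, 0 °C
Reagents that add atoms: none
Why: Sterically differentiated desilylation should cleave the primary TBS ether well before the hindered secondary one, and the buffered fluoride avoids acid-promoted closure of the hydroxy ester to the six-membered lactone.

Step 14
Reactants: 19 the primary alcohol of step 13
Product: 20 methyl (3R)-3-(tert-butyldimethylsilyloxy)-5-iodo-2-methylidenepentanoate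
Conditions: I2, PPh3, imidazole, CH2Cl2, 0 °C
Reagents that add atoms: iodine, II
Why: Appel-type iodination of a primary alcohol with preformed Ph3PI2 is fast and neutral, and it leaves no free phosphine to add to the acrylate.

Step 15
Reactants: 20 methyl (3R)-3-(tert-butyldimethylsilyloxy)-5-iodo-2-methylidenepentanoate; 13 C9 triethylsilyl ether of 12
Product: 22 methyl (3R,6E,8S,9R,12E)-3-(tert-butyldimethylsilyloxy)-12-methyl-2-methylidene-14-(phenylsulfonyl)-9-(prop-1-en-2-yl)-8-(triethylsilyloxy)-6-(triethylsilyloxymethyl)tetradeca-6,12-dienoate, via alkylzinc iodide 21 (not isolated)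
Conditions: Zn dust, LiCl, THF, 35 °C; then 13, Pd(dppf)Cl2 (5 mol%), THF, rt
Reagents that add atoms: none
Why: LiCl-assisted zinc insertion into the primary iodide tolerates the ester, and the Negishi sp3–sp2 coupling should replace iodine by C12 with retention (so C12 ends cis to C9), the wide-bite-angle dppf favouring reductive elimination over β-hydride loss.

Step 16
Reactants: 22 the seco ester of step 15
Product: 23 (3R,6E,8S,9R,12E)-3-(tert-butyldimethylsilyloxy)-12-methyl-2-methylidene-14-(phenylsulfonyl)-9-(prop-1-en-2-yl)-8-(triethylsilyloxy)-6-(triethylsilyloxymethyl)tetradeca-6,12-dien-1-ol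
Conditions: i-Bu2AlH, CH2Cl2, −78 °C
Reagents that add atoms: none
Why: 1,2-Reduction of an α-substituted acrylate by i-Bu2AlH should give the 2-substituted allylic alcohol and leave the sulfone, the alkenes and the three silyl ethers untouched.

Step 17
Reactants: 23 the seco allylic alcohol of step 16
Product: 24 tert-butyl carbonate of 23 (seco C3 allylic phenyl sulfone with a C2 allylic OCO2t-Bu group)
Conditions: Boc2O, DMAP (cat.), CH2Cl2, 0 °C to rt
Reagents that add atoms: di-tert-butyl dicarbonate, CC(C)(C)OC(=O)OC(=O)OC(C)(C)C
Why: DMAP-catalysed O-acylation of the primary alcohol installs the leaving group, and a tert-butyl carbonate is chosen because the alkoxide it releases in step 18 is a stronger base and a much poorer nucleophile toward an allyl ligand than methoxide.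

Step 18
Reactants: 24 tert-butyl carbonate of 23
Product: 25 (4E,8R,9S,10E,14R)-14-(tert-butyldimethylsilyloxy)-5-methyl-1-methylidene-3-(phenylsulfonyl)-8-(prop-1-en-2-yl)-9-(triethylsilyloxy)-11-(triethylsilyloxymethyl)cyclotetradeca-4,10-diene, both C3 epimers (route numbering)
Conditions: Pd(PPh3)4 (10 mol%), dppe (10 mol%), THF, 45 °C, 24 added by syringe pump over 12 h, final about 1 mM
Reagents that add atoms: none
Why: Zerovalent palladium ionises the primary allylic tert-butyl carbonate with loss of CO2 to a cationic π-allylpalladium substituted only at its central carbon C1, and the tert-butoxide set free, too bulky to be trapped as an allyl ether, deprotonates the C3–H activated by both sulfonyl and vinyl groups (pKa near 23 on the DMSO scale), so the carbanion arises only beside its electrophile and attacks an allyl terminus on the face away from the metal, forming C2–C3 and returning the catalyst. The closest known reaction type is the intramolecular Tsuji–Trost allylic alkylation of sulfone-stabilised carbanions run from allylic carbonates without added base, an established way to medium and large carbocycles. The one ring formed, the 14-membered carbocycle, closes end to end in exo fashion (the metal departs outside the new ring), and since both allyl ends are CH2 groups on C1 each of them leads to the same ring size and the same 1-methylidene product. The only new stereocentre, C3, is not controlled and need not be, because step 19 turns it into CH2, while C8, C9 and C14 are spectators. The step needs α- rather than γ-attack of the ambident anion, which the fully substituted methyl-bearing C5 enforces; it needs ring closure rather than oligomerisation, which slow addition to high dilution secures; and it needs ionisation of the carbonate alone, which holds because the silyl ethers at C9, C14 and C18 are not leaving groups and the allylic sulfone ionises appreciably only at higher temperature. β-Hydride elimination is not open to this allyl complex, since in either σ-allyl form the carbon next to the metal-bearing CH2 is the hydrogen-free C1.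

Step 19
Reactants: 25 the macrocyclic C3 sulfone of step 18
Product: 26 (4E,8R,9S,10E,14R)-14-(tert-butyldimethylsilyloxy)-5-methyl-1-methylidene-8-(prop-1-en-2-yl)-9-(triethylsilyloxy)-11-(triethylsilyloxymethyl)cyclotetradeca-4,10-diene
Conditions: PdCl2(dppp) (10 mol%), LiBHEt3, THF, 0 °C to rt
Reagents that add atoms: none
Why: Palladium-catalysed hydride substitution of an allylic sulfone ionises C3–S to the C3–C5 allyl complex and should deliver hydride to the less substituted C3, which keeps the trisubstituted E C4=C5 alkene in place as in prenyl-type sulfones.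

Step 20
Reactants: 26 the desulfonylated macrocycle of step 19
Product: 27 (4E,8R,9S,10E,14R)-14-(tert-butyldimethylsilyloxy)-11-(hydroxymethyl)-5-methyl-1-methylidene-8-(prop-1-en-2-yl)cyclotetradeca-4,10-dien-9-ol
Conditions: PPTS, MeOH/CH2Cl2, 0 °C to rt
Reagents that add atoms: none
Why: Mild acid methanolysis should remove both TES ethers while the much less labile secondary TBS ether at C14 stays.

Step 21
Reactants: 27 the C9,C18 diol of step 20
Product: 28 C9,C18 diacetate of 27
Conditions: Ac2O, pyridine, DMAP (cat.), CH2Cl2, rt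
Reagents that add atoms: acetic anhydride, CC(=O)OC(C)=O
Why: DMAP-catalysed acetylation esterifies the primary and the hindered secondary allylic alcohol after the last palladium step, so no allylic acetate ever meets zerovalent palladium.

Step 22
Reactants: 28 the diacetate of step 21
Product: 29 CNP0077636.1, (4E,8R,9S,10E,14R)-9-acetoxy-11-(acetoxymethyl)-14-hydroxy-5-methyl-1-methylidene-8-(prop-1-en-2-yl)cyclotetradeca-4,10-diene
Conditions: HF·pyridine, pyridine, THF, 0 °C to rt
Reagents that add atoms: none
Why: Buffered fluoride desilylation should free the C14 hydroxyl without cleaving or shifting the remote acetates.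

## Compound list

1 | geranyl bromide, (2E)-1-bromo-3,7-dimethylocta-2,6-diene | CC(C)=CCC/C(C)=C/CBr | starting material
2 | geranyl phenyl sulfone | O=S(=O)(c1ccccc1)C/C=C(\C)CCC=C(C)C | intermediate
3 | (2E,6E)-2,6-dimethyl-8-(phenylsulfonyl)octa-2,6-dien-1-ol | O=S(=O)(c1ccccc1)C/C=C(\C)CC/C=C(\C)CO | intermediate
4 | [(2E,6E)-8-bromo-3,7-dimethylocta-2,6-dien-1-yl]sulfonylbenzene | O=S(=O)(c1ccccc1)C/C=C(\C)CC/C=C(\C)CBr | intermediate
5 | pinacol [(2E,6E)-2,6-dimethyl-8-(phenylsulfonyl)octa-2,6-dien-1-yl]boronate | O=S(=O)(c1ccccc1)C/C=C(\C)CC/C=C(\C)CB1OC(C)(C)C(C)(C)O1 | intermediate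
6 | but-2-yne-1,4-diol | OCC#CCO | starting material
7 | 4-(triethylsilyloxy)but-2-yn-1-ol | OCC#CCO[Si](CC)(CC)CC | intermediate
8 | cyclic sodium alkenylalanate (five-membered O–Al–C11=C10–C9 ring, two 2-methoxyethoxy ligands), not isolated | [Na+].COCCO[Al-]1(OCCOC)OCC=C1CO[Si](CC)(CC)CC | intermediate
9 | (2Z)-3-iodo-4-(triethylsilyloxy)but-2-en-1-ol | OC/C=C(/CO[Si](CC)(CC)CC)I | intermediate
10 | (2Z)-3-iodo-4-(triethylsilyloxy)but-2-enal | O=C/C=C(/CO[Si](CC)(CC)CC)I | intermediate
11 | O-pinacolboryl ether of 12, not isolated | O=S(=O)(c1ccccc1)C/C=C(\C)CC[C@H](C(=C)C)[C@@H](OB1OC(C)(C)C(C)(C)O1)/C=C(/CO[Si](CC)(CC)CC)I | intermediate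
12 | (2Z,4R,5R,8E)-2-iodo-8-methyl-10-(phenylsulfonyl)-5-(prop-1-en-2-yl)-1-(triethylsilyloxy)deca-2,8-dien-4-ol | O=S(=O)(c1ccccc1)C/C=C(\C)CC[C@H](C(=C)C)[C@@H](O)/C=C(/CO[Si](CC)(CC)CC)I | intermediate
13 | C9 (chain C4) triethylsilyl ether of 12 | O=S(=O)(c1ccccc1)C/C=C(\C)CC[C@H](C(=C)C)[C@@H](O[Si](CC)(CC)CC)/C=C(/CO[Si](CC)(CC)CC)I | intermediate
14 | 3-(tert-butyldimethylsilyloxy)propanal | O=CCCO[Si](C)(C)C(C)(C)C | starting material
15 | 1,1,1,3,3,3-hexafluoropropan-2-yl acrylate | C=CC(=O)OC(C(F)(F)F)C(F)(F)F | starting material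
16 | 1,1,1,3,3,3-hexafluoropropan-2-yl (3R)-5-(tert-butyldimethylsilyloxy)-3-hydroxy-2-methylidenepentanoate | CC(C)(C)[Si](C)(C)OCC[C@@H](O)C(=C)C(=O)OC(C(F)(F)F)C(F)(F)F | intermediate
17 | methyl (3R)-5-(tert-butyldimethylsilyloxy)-3-hydroxy-2-methylidenepentanoate | CC(C)(C)[Si](C)(C)OCC[C@@H](O)C(=C)C(=O)OC | intermediate
18 | methyl (3R)-3,5-bis(tert-butyldimethylsilyloxy)-2-methylidenepentanoate | CC(C)(C)[Si](C)(C)OCC[C@@H](O[Si](C)(C)C(C)(C)C)C(=C)C(=O)OC | intermediate
19 | methyl (3R)-3-(tert-butyldimethylsilyloxy)-5-hydroxy-2-methylidenepentanoate | OCC[C@@H](O[Si](C)(C)C(C)(C)C)C(=C)C(=O)OC | intermediate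
20 | methyl (3R)-3-(tert-butyldimethylsilyloxy)-5-iodo-2-methylidenepentanoate | ICC[C@@H](O[Si](C)(C)C(C)(C)C)C(=C)C(=O)OC | intermediate
21 | [(3R)-3-(tert-butyldimethylsilyloxy)-4-(methoxycarbonyl)pent-4-en-1-yl]zinc iodide, not isolated | I[Zn]CC[C@@H](O[Si](C)(C)C(C)(C)C)C(=C)C(=O)OC | intermediate
22 | methyl (3R,6E,8S,9R,12E)-3-(tert-butyldimethylsilyloxy)-12-methyl-2-methylidene-14-(phenylsulfonyl)-9-(prop-1-en-2-yl)-8-(triethylsilyloxy)-6-(triethylsilyloxymethyl)tetradeca-6,12-dienoate | O=S(=O)(c1ccccc1)C/C=C(\C)CC[C@H](C(=C)C)[C@@H](O[Si](CC)(CC)CC)/C=C(/CO[Si](CC)(CC)CC)CC[C@@H](O[Si](C)(C)C(C)(C)C)C(=C)C(=O)OC | intermediate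
23 | corresponding tetradeca-6,12-dien-1-ol (3R,6E,8S,9R,12E), seco allylic alcohol | O=S(=O)(c1ccccc1)C/C=C(\C)CC[C@H](C(=C)C)[C@@H](O[Si](CC)(CC)CC)/C=C(/CO[Si](CC)(CC)CC)CC[C@@H](O[Si](C)(C)C(C)(C)C)C(=C)CO | intermediate
24 | tert-butyl carbonate of 23, precursor of the key step | O=S(=O)(c1ccccc1)C/C=C(\C)CC[C@H](C(=C)C)[C@@H](O[Si](CC)(CC)CC)/C=C(/CO[Si](CC)(CC)CC)CC[C@@H](O[Si](C)(C)C(C)(C)C)C(=C)COC(=O)OC(C)(C)C | intermediate
25 | 14-membered C3 phenyl sulfone (4E,8R,9S,10E,14R; C3 epimers), C9 and C18 OTES, C14 OTBS | C=C1CC(S(=O)(=O)c2ccccc2)/C=C(\C)CC[C@H](C(=C)C)[C@@H](O[Si](CC)(CC)CC)/C=C(/CO[Si](CC)(CC)CC)CC[C@H]1O[Si](C)(C)C(C)(C)C | intermediate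
26 | desulfonylated macrocycle (4E,8R,9S,10E,14R), C9 and C18 OTES, C14 OTBS | C=C1CC/C=C(\C)CC[C@H](C(=C)C)[C@@H](O[Si](CC)(CC)CC)/C=C(/CO[Si](CC)(CC)CC)CC[C@H]1O[Si](C)(C)C(C)(C)C | intermediate
27 | C9,C18 diol, C14 OTBS | C=C1CC/C=C(\C)CC[C@H](C(=C)C)[C@@H](O)/C=C(/CO)CC[C@H]1O[Si](C)(C)C(C)(C)C | intermediate
28 | C9,C18 diacetate, C14 OTBS | C=C1CC/C=C(\C)CC[C@H](C(=C)C)[C@@H](OC(C)=O)/C=C(/COC(C)=O)CC[C@H]1O[Si](C)(C)C(C)(C)C | intermediate
29 | CNP0077636.1 | C=C1CC/C=C(\C)CC[C@H](C(=C)C)[C@@H](OC(C)=O)/C=C(/COC(C)=O)CC[C@H]1O | target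

## Step count and risks

Total step count: 22.
Longest linear sequence: 14 steps (steps 1–4, 8, 9 and 15–22).

**Step 18.** Proton transfer from C3 to tert-butoxide and attack of a singly stabilised carbanion on the allyl ligand may be too slow at high dilution. Intermolecular alkylation could then take over, or reversible ionisation of the allylic sulfone could let the C4=C5 geometry drift. The fallback keeps the C2–C3 closure but drops the metal. It sets out from 23, which CBr4 and PPh3 in CH2Cl2 at 0 °C should convert into the seco allylic bromide F1. Slow addition of F1 to NaN(SiMe3)2 in THF at −78 to 0 °C under high dilution is the classical intramolecular alkylation of a preformed sulfonyl carbanion. Direct and allyl-shifted displacement again converge on one product, and the sequence comes back to the route at 25.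

**Step 8.** Facial selectivity on a Z β-iodo enal may be poor, and geometric drift of the enal or the boronate would erode the anti relationship. The fallback exchanges boron and Brønsted acid for silicon and a chiral Lewis base. It sets out from 4, which HSiCl3, CuCl (cat.) and Et3N in Et2O should convert, without allylic shift, into the E allyltrichlorosilane F2. Reaction of F2 with 10 in CH2Cl2 at −78 °C uses i-Pr2NEt and the enantiomer of a 2,2'-bispyrrolidine-derived bisphosphoramide that directs Re-face attack. This reaction type is at its best with conjugated aldehydes and is anti-selective through a closed chair at hexacoordinate silicon. It should give the trichlorosilyl ether F3, and aqueous work-up comes back to the route at 12.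

**Step 15.** Oxidative addition and transmetalation at the crowded trisubstituted iodide may be slow. That would leave time for intramolecular carbopalladation of the nearby isopropenyl group or for protodezincation of the zinc reagent. The fallback reverses the order of the two fragment unions, so the coupling takes place on a small, unhindered iodide. It sets out from 21 and 9, which are coupled with Pd(OAc)2 and SPhos in THF at rt with slow addition of 21; these conditions tolerate a free hydroxyl. The product should be the allylic alcohol F4, which MnO2 in CH2Cl2 should oxidise to the enal F5. Allylboration of F5 with 5 under (R)-TRIP as in step 8 should give the boryl ether F6, and after work-up the anti homoallylic alcohol F7. TESOTf and 2,6-lutidine then come back to the route at 22.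

## Further compounds

F1 | step 18 | seco allylic bromide (23 with C2–Br in place of C2–OH) | O=S(=O)(c1ccccc1)C/C=C(\C)CC[C@H](C(=C)C)[C@@H](O[Si](CC)(CC)CC)/C=C(/CO[Si](CC)(CC)CC)CC[C@@H](O[Si](C)(C)C(C)(C)C)C(=C)CBr
F2 | step 8 | trichloro[(2E,6E)-2,6-dimethyl-8-(phenylsulfonyl)octa-2,6-dien-1-yl]silane | O=S(=O)(c1ccccc1)C/C=C(\C)CC/C=C(\C)C[Si](Cl)(Cl)Cl
F3 | step 8 | O-trichlorosilyl ether of 12 | O=S(=O)(c1ccccc1)C/C=C(\C)CC[C@H](C(=C)C)[C@@H](O[Si](Cl)(Cl)Cl)/C=C(/CO[Si](CC)(CC)CC)I
F4 | step 15 | methyl (3R,6E)-3-(tert-butyldimethylsilyloxy)-8-hydroxy-2-methylidene-6-(triethylsilyloxymethyl)oct-6-enoate | OC/C=C(/CO[Si](CC)(CC)CC)CC[C@@H](O[Si](C)(C)C(C)(C)C)C(=C)C(=O)OC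
F5 | step 15 | methyl (3R,6E)-3-(tert-butyldimethylsilyloxy)-2-methylidene-8-oxo-6-(triethylsilyloxymethyl)oct-6-enoate | O=C/C=C(/CO[Si](CC)(CC)CC)CC[C@@H](O[Si](C)(C)C(C)(C)C)C(=C)C(=O)OC
F6 | step 15 | O-pinacolboryl ether of F7 | O=S(=O)(c1ccccc1)C/C=C(\C)CC[C@H](C(=C)C)[C@@H](OB1OC(C)(C)C(C)(C)O1)/C=C(/CO[Si](CC)(CC)CC)CC[C@@H](O[Si](C)(C)C(C)(C)C)C(=C)C(=O)OC
F7 | step 15 | methyl (3R,6E,8S,9R,12E)-3-(tert-butyldimethylsilyloxy)-8-hydroxy-12-methyl-2-methylidene-14-(phenylsulfonyl)-9-(prop-1-en-2-yl)-6-(triethylsilyloxymethyl)tetradeca-6,12-dienoate | O=S(=O)(c1ccccc1)C/C=C(\C)CC[C@H](C(=C)C)[C@@H](O)/C=C(/CO[Si](CC)(CC)CC)CC[C@@H](O[Si](C)(C)C(C)(C)C)C(=C)C(=O)OC
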